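**Plan**
Retrosynthetic cuts, in order:
- The C5–OH and the side-chain acid are rejoined as an enol lactone (ring C).
- The C8–prenyl bond is undone by a retro-[3,3] shift to an aromatic O7 1,1-dimethylallyl ether.
- The C8–CH2(cyclobutyl) bond goes back to an aryl iodide and an alkylzinc.
- The C4–C4a bond opens ring B.
- The O1–C2 bond separates a hydroxy ester from a coumarin.

Enabling feature: ring B is the chain O1–C2–C3–C4. This is a 3-oxy-2-methylbutanoyl unit spanning O1 on C8a and the adjacent ring-A carbon C4a. A 3-aryloxy-2-methylbutanoic acid can therefore close ring B by acylating C4a of the phloroglucinol-type ring A.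

Forward order: ring A is bought. Ring C is made first (Pechmann condensation, later 1,4-reduction). The C4 chain is attached at O1, and ring B closes by Friedel–Crafts acylation. The cyclobutane (ring D, from verbenone) is coupled at C8. The Claisen shift dearomatises ring A, and ring C is opened last.

Stereochemistry:
- C2 comes from (S)-3-hydroxybutanoate with Mitsunobu inversion.
- C3 comes from anti-selective dianion methylation.
- C1' comes from ligand-controlled copper hydride addition.
- Both ring-D centres come from (+)-verbenone.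
- C8 is set by relay from C1' through the O7 ether in the [3,3] shift.

Key step: step 7

Locants: the Why lines use the chromanone numbering of the target (O1, C2–C8a; C1' is the propyl-bearing carbon). Names of the bicyclic intermediates use coumarin numbering, where coumarin O7 = O1, C8 = C4a, lactone O = O5, C4a = C6, C5–O = O7, C6 = C8 and C4 = C1'.

Assumption: (R)-DTBM-SEGPHOS is taken to direct hydride to the face of C1' that gives the (S) centre. If the sense is the opposite, the (S) ligand is used. (1R,5R)-(+)-Verbenone is taken as purchasable.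

**Route**

Step 1
Reactants: 1 tert-butyl (S)-3-hydroxybutanoate
Product: 3 tert-butyl (2S,3S)-3-hydroxy-2-methylbutanoate, via dilithium alkoxide enolate 2 (not isolated)
Conditions: LDA (2.2 equiv), THF, −78 to −20 °C; MeI, DMPU, −78 to 0 °C; H2O
Reagents that add atoms: iodomethane, CI
Why: Fráter–Seebach alkylation, in which the chelated dianion 2 is methylated on the face opposite the carbinol methyl group, so the new centre (later C3) is set anti to the existing one.

Step 2
Reactants: 4 phloroglucinol; 5 ethyl 3-oxohexanoate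
Product: 6 5,7-dihydroxy-4-propylcoumarin
Conditions: conc. H2SO4, 0 °C to rt
Reagents that add atoms: none
Why: Pechmann condensation of a highly activated phenol with a β-keto ester, and the threefold symmetry of 4 leaves no regiochemical choice.

Step 3
Reactants: 6 5,7-dihydroxy-4-propylcoumarin; 3 tert-butyl (2S,3S)-3-hydroxy-2-methylbutanoate
Product: 7 tert-butyl (2S,3R)-3-[(5-hydroxy-2-oxo-4-propyl-2H-chromen-7-yl)oxy]-2-methylbutanoate
Conditions: PPh3, DIAD, THF, 0 °C to rt
Reagents that add atoms: none
Why: Mitsunobu etherification, in which the 7-OH (conjugated to the lactone carbonyl, hence more acidic, and free of the peri propyl group that screens the 5-OH) displaces the activated carbinol oxygen by SN2 with inversion, turning the anti alcohol into the syn ether and setting C2 as (R).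

Step 4
Reactants: 7 the 5-hydroxycoumarin ether
Product: 8 tert-butyl (2S,3R)-2-methyl-3-{[2-oxo-4-propyl-5-(triisopropylsilyloxy)-2H-chromen-7-yl]oxy}butanoate
Conditions: TIPSOTf, 2,6-lutidine, CH2Cl2, 0 °C
Reagents that add atoms: triisopropylsilyl trifluoromethanesulfonate, CC(C)[Si](OS(=O)(=O)C(F)(F)F)(C(C)C)C(C)C
Why: Silyl ether formation with a silyl triflate and a hindered weak base covers O7 without exposing the β-aryloxy ester to E1cB conditions, and an aryl TIPS ether withstands the later acidic steps.

Step 5
Reactants: 8 the 5-O-TIPS coumarin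
Product: 10 tert-butyl (2S,3R)-2-methyl-3-{[(4S)-2-oxo-4-propyl-5-(triisopropylsilyloxy)chroman-7-yl]oxy}butanoate, via boron enolate 9 (not isolated)
Conditions: CuCl (5 mol %), NaOt-Bu (6 mol %), (R)-DTBM-SEGPHOS (5.5 mol %), pinacolborane (1.5 equiv), toluene, rt; aq NH4Cl
Reagents that add atoms: none
Why: Copper hydride catalysed asymmetric 1,4-hydroboration (conjugate reduction) of a 4-substituted coumarin, in which the chiral bisphosphine selects the face of C1' for hydride delivery and so sets (S), while trapping as 9 prevents further reduction of the lactone carbonyl.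

Step 6
Reactants: 10 the (4S)-dihydrocoumarin tert-butyl ester
Product: 11 (2S,3R)-2-methyl-3-{[(4S)-2-oxo-4-propyl-5-(triisopropylsilyloxy)chroman-7-yl]oxy}butanoic acid
Conditions: CF3CO2H–CH2Cl2 1:3, Et3SiH (2.5 equiv), 0 °C to rt
Reagents that add atoms: none
Why: Acidolysis of a tert-butyl ester with Et3SiH intercepting the tert-butyl cation before it can alkylate ring A, so the acid is released without base and neither loss of the phenol nor α-epimerisation can occur.

Step 7
Reactants: 11 the (2S,3R)-3-aryloxy-2-methylbutanoic acid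
Product: 13 O7-TIPS lactone-chromanone (cis-2R,3S ring B; 1'S; C8–H), via acyl trifluoroacetate 12 (not isolated)
Conditions: (CF3CO)2O (3 equiv), CH2Cl2–CF3CO2H 10:1, 0 °C to rt
Reagents that add atoms: none
Why: Trifluoroacetic anhydride converts 11 into the mixed anhydride 12, which under the acid present serves as an acylium donor; C4a attacks it and the arenium ion loses its proton to give the aryl ketone, an intramolecular Friedel–Crafts acylation of the type that routinely turns 3-aryloxypropanoic acids into chroman-4-ones. Ring B closes as a six-membered ring, 6-exo-trig at the acyl carbon (the C=O stays outside the new ring), forming only the C4–C4a bond. No stereocentre is created: C2 and C3 travel in the tether, and the syn acid maps onto the cis-2,3-dimethyl ring. The step needs site selectivity between C4a and C8, both ortho to O1: C4a is para to the O7 donor, which is the 4-position of a resorcinol diether and the normal site of acylation, whereas C8 is the 2-position wedged between two oxygens and is covered by the triisopropylsilyl group, which the C6 side chain forces to lean toward C8. It also needs retention at C3, which the absence of base, the low temperature and the high reactivity of the ring secure. The lactone tied back at O5 and the aryl silyl ether are inert to anhydrous acid.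

Step 8
Reactants: 13 O7-TIPS lactone-chromanone
Product: 14 O7–H lactone-chromanone (7-hydroxy; C8–H)
Conditions: HF·pyridine, THF, 0 °C to rt
Reagents that add atoms: none
Why: Fluoride desilylation in an acidic medium frees O7 without any nucleophilic base that could open ring C, let it reclose on O7, or epimerise C3.

Step 9
Reactants: 14 O7–H lactone-chromanone
Product: 15 8-iodo-7-hydroxy lactone-chromanone
Conditions: NIS (1.05 equiv), CH2Cl2, 0 °C, dark
Reagents that add atoms: N-iodosuccinimide, O=C1CCC(=O)N1I
Why: Electrophilic aromatic iodination, for which C8 is the only ring carbon still bearing hydrogen and is activated by the ortho phenol and ortho O1.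

Step 10
Reactants: 16 (1R,5R)-(+)-verbenone
Product: 18 (1R,3S)-3-acetyl-2,2-dimethylcyclobutane-1-carboxylic acid, via alpha-keto acid 17 (not isolated)
Conditions: RuCl3·xH2O (2 mol %), NaIO4 (4.5 equiv), EtOAc–MeCN–H2O, rt
Reagents that add atoms: sodium periodate, [Na+].[O-]I(=O)(=O)=O; water, O
Why: RuO4-catalysed oxidative cleavage of the enone C=C gives the methyl ketone and the keto acid 17, which is oxidatively decarboxylated in the same pot, and both ring-D centres and their cis relationship are inherited unchanged from the bicyclic terpene.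

Step 11
Reactants: 18 the cis keto acid
Product: 19 (1R,3R)-2,2-dimethyl-3-(prop-1-en-2-yl)cyclobutane-1-carboxylic acid
Conditions: Ph3PCH3Br (2.5 equiv), KOt-Bu (3.5 equiv), THF, 0 °C to rt; 1 M HCl
Reagents that add atoms: methyltriphenylphosphonium bromide, C[P+](c1ccccc1)(c1ccccc1)c1ccccc1.[Br-]
Why: Wittig methylenation of the methyl ketone run on the free acid with one extra equivalent of base, and the cis geometry should hold because enolisation toward the ring would place an exocyclic double bond on the cyclobutane next to the quaternary carbon.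

Step 12
Reactants: 19 the isopropenyl acid
Product: 20 [(1R,3R)-2,2-dimethyl-3-(prop-1-en-2-yl)cyclobutyl]methanol
Conditions: LiAlH4, Et2O, 0 °C to rt
Reagents that add atoms: none
Why: Hydride reduction of a carboxylic acid to the primary alcohol leaves the isolated alkene and both stereocentres untouched.

Step 13
Reactants: 20 the cyclobutylmethanol
Product: 21 (1R,3R)-1-(iodomethyl)-2,2-dimethyl-3-(prop-1-en-2-yl)cyclobutane
Conditions: I2, PPh3, imidazole, CH2Cl2, 0 °C to rt
Reagents that add atoms: iodine, II
Why: Appel-type iodination proceeds by SN2 at the primary carbon, so no cyclobutylcarbinyl cation forms and the ring cannot rearrange.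

Step 14
Reactants: 21 the cyclobutylmethyl iodide; 15 8-iodo-7-hydroxy lactone-chromanone
Product: 23 8-{[(1S,3R)-2,2-dimethyl-3-(prop-1-en-2-yl)cyclobutyl]methyl}-7-hydroxy lactone-chromanone, via cyclobutylmethylzinc iodide 22 (not isolated)
Conditions: 21 (2 equiv), Zn dust, LiCl, THF, 40 °C; then 15, Pd(OAc)2 (5 mol %), SPhos (10 mol %), THF, rt to 40 °C
Reagents that add atoms: none
Why: Negishi sp3–sp2 cross-coupling, in which primary alkylzinc iodides are known to couple with unprotected iodophenols faster than they are protonated when a bulky biaryl phosphine is used, and the neutral medium tolerates lactone, ketone and alkene.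

Step 15
Reactants: 24 2-methylbut-3-en-2-ol
Product: 25 tert-butyl 2-methylbut-3-en-2-yl carbonate
Conditions: n-BuLi, THF, 0 °C; Boc2O, 0 °C to rt
Reagents that add atoms: di-tert-butyl dicarbonate, CC(C)(C)OC(=O)OC(=O)OC(C)(C)C
Why: O-acylation of the lithium alkoxide of a tertiary alcohol by the dicarbonate is the standard preparation of this allylic carbonate.

Step 16
Reactants: 23 the C8-alkylated phenol; 25 tert-butyl 2-methylbut-3-en-2-yl carbonate
Product: 26 O7 1,1-dimethylallyl ether of 23
Conditions: Pd(PPh3)4 (10 mol %), 25 (1.5 equiv), THF, 0 °C; filtration through silica at 0 °C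
Reagents that add atoms: none
Why: Tsuji–Trost O-allylation, in which zerovalent palladium ionises 25 with loss of CO2, the released tert-butoxide deprotonates the acidic O7–H, and the phenoxide attacks the more substituted allyl terminus under kinetic control, the established route to aryl 1,1-dimethylallyl ethers that needs no external base and so spares the cis ring B.

Step 17
Reactants: 26 the O7 1,1-dimethylallyl ether
Product: 27 (8R)-8-prenyl dienone enol lactone
Conditions: toluene (degassed), 110 °C
Reagents that add atoms: none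
Why: Dearomative aromatic Claisen rearrangement, a [3,3] shift onto an occupied ortho carbon that is known to stop at the 6,6-disubstituted cyclohexa-2,4-dienone when ring oxygens stabilise it as a vinylogous ester; C8 with its unbranched CH2 substituent is the less crowded terminus compared with ring-locked C6, strain relief in the doubly flanked tertiary ether and formation of the trisubstituted alkene drive the shift, and C8 is set by relay from C1', whose propyl group sits pseudoaxial on ring C to avoid O7 and thereby forces the perpendicular O7–CMe2 bond, and with it the suprafacially delivered prenyl group, onto the opposite face of ring A, which corresponds to (8R).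

Step 18
Reactants: 27 the dienone enol lactone
Product: 28 CNP0364345.1 (target acid)
Conditions: LiOH (2.1 equiv), THF–H2O, 0 °C, short contact; 1 M HCl to pH 3, 0 °C
Reagents that add atoms: lithium hydroxide, [Li+].[OH-]
Why: Hydrolysis of an activated enol ester, whose leaving group is the enolate of a vinylogous acid, is fast at 0 °C, and the delocalised anion then lowers the acidity of C3–H and makes O1 a poor leaving group, so C3, C2 and C8 are kept and acidification gives the C5 enol hydrogen-bonded to C4=O.

**Compound list**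
1 | tert-butyl (S)-3-hydroxybutanoate | C[C@H](O)CC(=O)OC(C)(C)C | starting material
2 | dilithium alkoxide enolate of 1 | [Li+].[Li+].C[C@H]([O-])/C=C(\[O-])OC(C)(C)C | intermediate
3 | tert-butyl (2S,3S)-3-hydroxy-2-methylbutanoate | C[C@H](O)[C@H](C)C(=O)OC(C)(C)C | intermediate
4 | phloroglucinol | Oc1cc(O)cc(O)c1 | starting material
5 | ethyl 3-oxohexanoate | CCCC(=O)CC(=O)OCC | starting material
6 | 5,7-dihydroxy-4-propylcoumarin | CCCC1=CC(=O)Oc2cc(O)cc(O)c12 | intermediate
7 | tert-butyl (2S,3R)-3-[(5-hydroxy-2-oxo-4-propyl-2H-chromen-7-yl)oxy]-2-methylbutanoate | CCCC1=CC(=O)Oc2cc(O[C@H](C)[C@H](C)C(=O)OC(C)(C)C)cc(O)c12 | intermediate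
8 | 5-O-TIPS ether of 7 | CCCC1=CC(=O)Oc2cc(O[C@H](C)[C@H](C)C(=O)OC(C)(C)C)cc(O[Si](C(C)C)(C(C)C)C(C)C)c12 | intermediate
9 | (4S)-2-(pinacolboryloxy)-4H-chromene boron enolate | c1c(O[Si](C(C)C)(C(C)C)C(C)C)c2[C@@H](CCC)C=C(OB3OC(C)(C)C(C)(C)O3)Oc2cc1O[C@H](C)[C@H](C)C(=O)OC(C)(C)C | intermediate
10 | tert-butyl (2S,3R)-2-methyl-3-{[(4S)-2-oxo-4-propyl-5-(triisopropylsilyloxy)chroman-7-yl]oxy}butanoate | c1c(O[Si](C(C)C)(C(C)C)C(C)C)c2[C@@H](CCC)CC(=O)Oc2cc1O[C@H](C)[C@H](C)C(=O)OC(C)(C)C | intermediate
11 | (2S,3R)-2-methyl-3-{[(4S)-2-oxo-4-propyl-5-(triisopropylsilyloxy)chroman-7-yl]oxy}butanoic acid | c1c(O[Si](C(C)C)(C(C)C)C(C)C)c2[C@@H](CCC)CC(=O)Oc2cc1O[C@H](C)[C@H](C)C(=O)O | intermediate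
12 | mixed trifluoroacetic anhydride of 11 | c1c(O[Si](C(C)C)(C(C)C)C(C)C)c2[C@@H](CCC)CC(=O)Oc2cc1O[C@H](C)[C@H](C)C(=O)OC(=O)C(F)(F)F | intermediate
13 | O7-TIPS lactone-chromanone: cis-(2R,3S)-2,3-dimethylchroman-4-one with O5 and C6 bridged by the (S)-CH(n-Pr)CH2C(=O) lactone, C7 OTIPS, C8 H | c1c(O[Si](C(C)C)(C(C)C)C(C)C)c2[C@@H](CCC)CC(=O)Oc2c3c1O[C@H](C)[C@H](C)C3=O | intermediate
14 | O7–H lactone-chromanone | c1c(O)c2[C@@H](CCC)CC(=O)Oc2c3c1O[C@H](C)[C@H](C)C3=O | intermediate
15 | 8-iodo-7-hydroxy lactone-chromanone | Ic1c(O)c2[C@@H](CCC)CC(=O)Oc2c3c1O[C@H](C)[C@H](C)C3=O | intermediate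
16 | (1R,5R)-(+)-verbenone | CC1=CC(=O)[C@@H]2C[C@H]1C2(C)C | starting material
17 | 2-[(1R,3S)-3-acetyl-2,2-dimethylcyclobutyl]-2-oxoacetic acid | CC(=O)[C@H]1C[C@@H](C(=O)C(=O)O)C1(C)C | intermediate
18 | (1R,3S)-3-acetyl-2,2-dimethylcyclobutane-1-carboxylic acid | CC(=O)[C@H]1C[C@@H](C(=O)O)C1(C)C | intermediate
19 | (1R,3R)-2,2-dimethyl-3-(prop-1-en-2-yl)cyclobutane-1-carboxylic acid | C=C(C)[C@H]1C[C@@H](C(=O)O)C1(C)C | intermediate
20 | [(1R,3R)-2,2-dimethyl-3-(prop-1-en-2-yl)cyclobutyl]methanol | C=C(C)[C@H]1C[C@@H](CO)C1(C)C | intermediate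
21 | (1R,3R)-1-(iodomethyl)-2,2-dimethyl-3-(prop-1-en-2-yl)cyclobutane | C=C(C)[C@H]1C[C@@H](CI)C1(C)C | intermediate
22 | cis-[2,2-dimethyl-3-(prop-1-en-2-yl)cyclobutyl]methylzinc iodide | C=C(C)[C@H]1C[C@@H](C[Zn]I)C1(C)C | intermediate
23 | 8-(cyclobutylmethyl)-7-hydroxy lactone-chromanone | C=C(C)[C@H]1C[C@@H](Cc2c(O)c3[C@@H](CCC)CC(=O)Oc3c4c2O[C@H](C)[C@H](C)C4=O)C1(C)C | intermediate
24 | 2-methylbut-3-en-2-ol | C=CC(C)(C)O | starting material
25 | tert-butyl 2-methylbut-3-en-2-yl carbonate | C=CC(C)(C)OC(=O)OC(C)(C)C | intermediate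
26 | O7 1,1-dimethylallyl ether of 23 | C=C(C)[C@H]1C[C@@H](Cc2c(OC(C)(C)C=C)c3[C@@H](CCC)CC(=O)Oc3c4c2O[C@H](C)[C@H](C)C4=O)C1(C)C | intermediate
27 | (8R)-8-prenyl-8-(cyclobutylmethyl) dienone enol lactone | C=C(C)[C@H]1C[C@@H](C[C@@]2(CC=C(C)C)C(=O)C([C@@H](CCC)CC(=O)O5)=C5C3=C2O[C@H](C)[C@H](C)C3=O)C1(C)C | intermediate
28 | CNP0364345.1 | C=C(C)[C@H]1C[C@@H](C[C@@]2(CC=C(C)C)C(=O)C([C@@H](CCC)CC(=O)O)=C(O)C3=C2O[C@H](C)[C@H](C)C3=O)C1(C)C | target

**Step count:** 18 steps in total.
**Longest linear sequence:** 12 steps (2, 3, 4, 5, 6, 7, 8, 9, 14, 16, 17, 18).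

**Steps most likely to fail**

Step 17.
- What may go wrong: the shift may show poor facial selectivity at C8. It may drift toward C6. The ether may ionise and lose isoprene before it rearranges.
- Fallback: intermolecular alkylative dearomatisation, setting out from 23. Its sodium phenoxide (NaH, 1.0 equiv, toluene, 0 °C) is treated as a suspension with 1-bromo-3-methylbut-2-ene.
- Basis: in a non-polar medium tight ion pairing directs the allylic halide to the ortho carbon. This is a long-established way to 6,6-disubstituted cyclohexadienones and dearomatised acylphloroglucinols.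
- Outcome: this should give 27 together with the 8-epi dienone enol lactone F1. The two are diastereomers and are separated by chromatography. The route is rejoined at 27.

Step 16.
- What may go wrong: the crowded phenoxide may attack the unsubstituted allyl terminus. Palladium may also re-ionise the ether and funnel material to C-allylation without stereocontrol.
- Fallback: setting out from 23, copper-catalysed propargylic etherification with 3-chloro-3-methylbut-1-yne (CuCl2 cat., DBU 1.0 equiv so that no free base remains, MeCN, −5 °C). The slim linear electrophile is far less demanding and should give the O7 1,1-dimethylpropargyl ether F2.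
- Return: semihydrogenation (H2, Pd on CaCO3 poisoned with Pb(OAc)2, quinoline, EtOAc) reduces the terminal alkyne ahead of the 1,1-disubstituted alkene. The route is rejoined at 26.

Step 3.
- What may go wrong: the activated β-hydroxy ester may undergo β-elimination to the tiglate ester faster than it is displaced.
- Fallback: the acidifying carbonyl is removed for the substitution, setting out from 3.
- LiAlH4 gives (2R,3S)-2-methylbutane-1,3-diol F3.
- TBSCl and imidazole silylate the primary hydroxyl to give (2S,3R)-4-(tert-butyldimethylsilyloxy)-3-methylbutan-2-ol F4.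
- Mitsunobu reaction with 6 gives, with inversion, the 5-hydroxycoumarin 7-ether F5.
- TIPSOTf and 2,6-lutidine give the 5-O-TIPS coumarin ether F6.
- The copper hydride and pinacolborane reduction of step 5 gives, through the boron enolate F7, the (4S)-dihydrocoumarin silyl ether F8.
- AcOH–THF–H2O removes only the primary alkyl TBS group to give the primary alcohol F9.
- TEMPO with PhI(OAc)2 in MeCN–H2O oxidises it through the aldehyde F10 to acid 11, where the route is rejoined.

**Further compounds**
F1 | step 17 | 8-epi dienone enol lactone (8S) | C=C(C)[C@H]1C[C@@H](C[C@]2(CC=C(C)C)C(=O)C([C@@H](CCC)CC(=O)O5)=C5C3=C2O[C@H](C)[C@H](C)C3=O)C1(C)C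
F2 | step 16 | O7 1,1-dimethylpropargyl ether of 23 | C=C(C)[C@H]1C[C@@H](Cc2c(OC(C)(C)C#C)c3[C@@H](CCC)CC(=O)Oc3c4c2O[C@H](C)[C@H](C)C4=O)C1(C)C
F3 | step 3 | (2R,3S)-2-methylbutane-1,3-diol | C[C@H](O)[C@H](C)CO
F4 | step 3 | (2S,3R)-4-(tert-butyldimethylsilyloxy)-3-methylbutan-2-ol | C[C@H](O)[C@H](C)CO[Si](C)(C)C(C)(C)C
F5 | step 3 | 7-{[(2R,3R)-4-(tert-butyldimethylsilyloxy)-3-methylbutan-2-yl]oxy}-5-hydroxy-4-propylcoumarin | CCCC1=CC(=O)Oc2cc(O[C@H](C)[C@H](C)CO[Si](C)(C)C(C)(C)C)cc(O)c12
F6 | step 3 | 5-O-TIPS ether of F5 | CCCC1=CC(=O)Oc2cc(O[C@H](C)[C@H](C)CO[Si](C)(C)C(C)(C)C)cc(O[Si](C(C)C)(C(C)C)C(C)C)c12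
F7 | step 3 | boron enolate from F6 | c1c(O[Si](C(C)C)(C(C)C)C(C)C)c2[C@@H](CCC)C=C(OB3OC(C)(C)C(C)(C)O3)Oc2cc1O[C@H](C)[C@H](C)CO[Si](C)(C)C(C)(C)C
F8 | step 3 | (4S)-dihydrocoumarin silyl ether | c1c(O[Si](C(C)C)(C(C)C)C(C)C)c2[C@@H](CCC)CC(=O)Oc2cc1O[C@H](C)[C@H](C)CO[Si](C)(C)C(C)(C)C
F9 | step 3 | primary alcohol from F8 | c1c(O[Si](C(C)C)(C(C)C)C(C)C)c2[C@@H](CCC)CC(=O)Oc2cc1O[C@H](C)[C@H](C)CO
F10 | step 3 | aldehyde from F9 | c1c(O[Si](C(C)C)(C(C)C)C(C)C)c2[C@@H](CCC)CC(=O)Oc2cc1O[C@H](C)[C@H](C)C=O
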